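**Assumption:** the target has no stereocentre, so "single enantiomer" is read as the achiral compound as drawn; ZnCl2 and BF3·OEt2 are counted as Lewis-acid promoters that do not enter the balanced equations.

## Retrosynthetic overview

1. Target 15 ⇒ isocaviunin 13 by a last-step Friedel–Crafts prenylation at C6, the only free CH of ring A; the acid-sensitive alkene is kept out of all earlier steps.
2. Ring C is the only ring formed: 13 ⇒ deoxybenzoin 10 plus a one-carbon unit (O1–C2 and C2–C3). Rings A and B are bought.
3. Key bond C3–C1′: the α-carbon of the A-ring ketone is turned into an enolonium (α-keto cation equivalent) and joined to a C–H of 1,2,4-trimethoxybenzene; both carbons are natively nucleophilic.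
4. A-ring ketone 5 ⇒ iretol by Hoesch acetylation, then 4,6-bis-MOM protection; the OH next to OMe is left free to become O1, which fixes 8-OMe over 6-OMe.

## Route

**Step 1**
Reactants: 1 iretol (2-methoxybenzene-1,3,5-triol); 2 acetonitrile
Product: 4 1-(2,4,6-trihydroxy-3-methoxyphenyl)ethan-1-one, via ketiminium chloride 3 (not isolated)
Conditions: ZnCl2, HCl(g), Et2O, 0 °C, 16 h; then H2O, reflux, 1 h
Reagents that add atoms: water O (carbonyl O of 4); hydrogen chloride Cl (chloride of 3 only)
Why: Houben–Hoesch acylation; the two free ring carbons of iretol are equivalent by symmetry, the iminium salt deactivates the ring against a second acylation, and water hydrolyses it to the ketone.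

**Step 2**
Reactants: 4 1-(2,4,6-trihydroxy-3-methoxyphenyl)ethan-1-one
Product: 5 1-[2-hydroxy-3-methoxy-4,6-bis(methoxymethoxy)phenyl]ethan-1-one
Conditions: MOMCl (2.1 eq), i-Pr2NEt (2.6 eq), CH2Cl2, 0 °C → rt
Reagents that add atoms: chloromethyl methyl ether COCCl
Why: Selective phenol O-alkylation; the unchelated 4-OH and the less hindered 6-OH should react, while the 2-OH wedged between the carbonyl (H-bond) and the OMe stays free, by analogy with 3-alkyl analogues and not proven for this substrate (checked by NOE: the lone ArH must see both OCH2O groups).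

**Step 3**
Reactants: 5 1-[2-hydroxy-3-methoxy-4,6-bis(methoxymethoxy)phenyl]ethan-1-one; 6 1,2,4-trimethoxybenzene
Product: 10 1-[2-hydroxy-3-methoxy-4,6-bis(methoxymethoxy)phenyl]-2-(2,4,5-trimethoxyphenyl)ethan-1-one, via bis-TMS silyl enol ether 7 (not isolated), via enolonium species 8 (not isolated), via O-TMS deoxybenzoin 9 (not isolated)
Conditions: i) TMSOTf (2.4 eq), Et3N (3 eq), CH2Cl2, 0 °C; pentane, filter under Ar, concentrate (crude, telescoped); ii) PhI(OH)OTs (1.2 eq), BF3·OEt2 (1.5 eq), CH2Cl2, −78 °C, 10 min; iii) 6 (3 eq), −78 → −30 °C; iv) aq. NaHCO3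
Reagents that add atoms: trimethylsilyl triflate C[Si](C)(C)OS(=O)(=O)C(F)(F)F (TMS groups of 7, 8, 9 only); Koser's reagent OI(c1ccccc1)OS(=O)(=O)c1ccc(C)cc1 (iodane part of 8 only); only 5 and 6 supply atoms to 10
Why: Proposed new method: the silyl enol ether attacks BF3-activated Koser's reagent to give an iodine(III) enolate (enolonium) whose α-carbon is strongly electrophilic because iodobenzene is a hypernucleofuge, and 1,2,4-trimethoxybenzene adds through C5 (ortho to one OMe, para to another) in a Friedel–Crafts-type step, the phenol being masked as its TMS ether so that I(III) meets only the enol ether; the closest known reaction type is hypervalent-iodine umpolung α-arylation of ketone silyl enol ethers with indoles and similar π-nucleophiles via preformed enolonium species.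

**Step 4**
Reactants: 10 1-[2-hydroxy-3-methoxy-4,6-bis(methoxymethoxy)phenyl]-2-(2,4,5-trimethoxyphenyl)ethan-1-one
Product: 13 isocaviunin (5,7-dihydroxy-8-methoxy-3-(2,4,5-trimethoxyphenyl)-4H-chromen-4-one), via enaminone 11 (not isolated), via bis-MOM isoflavone 12 (not isolated)
Conditions: DMF-DMA (3 eq), toluene, 90 °C until 11 is fully converted to 12; evaporate; 3 M HCl, MeOH, 60 °C, 2 h
Reagents that add atoms: N,N-dimethylformamide dimethyl acetal COC(OC)N(C)C (C2 of the chromone; also NMe2 of 11)
Why: Enaminone condensation at the activated CH2 followed by addition–elimination ring closure of the only free phenol (loss of Me2NH) is the standard DMF-DMA isoflavone synthesis from 2-hydroxydeoxybenzoins, and HCl/MeOH then cleaves both MOM acetals by transacetalisation.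

**Step 5**
Reactants: 13 isocaviunin; 14 2-methylbut-3-en-2-ol
Product: 15 6-prenylisocaviunin (5,7-dihydroxy-8-methoxy-6-(3-methylbut-2-en-1-yl)-3-(2,4,5-trimethoxyphenyl)-4H-chromen-4-one)
Conditions: BF3·OEt2 (1 eq), 14 (4 eq), dioxane, rt, 8 h (stop at partial conversion, recycle 13)
Reagents that add atoms: none
Why: Friedel–Crafts prenylation; BF3 ionises the tertiary allylic alcohol to the dimethylallyl cation, which is captured at its primary terminus by C6, the only unsubstituted carbon of ring A and the most nucleophilic one (flanked by two OH groups).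

## Compound list

1 | iretol (2-methoxybenzene-1,3,5-triol) | COc1c(O)cc(O)cc1O | starting material
2 | acetonitrile | CC#N | starting material
3 | 1-(2,4,6-trihydroxy-3-methoxyphenyl)ethan-1-iminium chloride | CC(=[NH2+])c1c(O)cc(O)c(OC)c1O.[Cl-] | intermediate
4 | 1-(2,4,6-trihydroxy-3-methoxyphenyl)ethan-1-one | CC(=O)c1c(O)cc(O)c(OC)c1O | intermediate
5 | 1-[2-hydroxy-3-methoxy-4,6-bis(methoxymethoxy)phenyl]ethan-1-one | CC(=O)c1c(OCOC)cc(OCOC)c(OC)c1O | intermediate
6 | 1,2,4-trimethoxybenzene | COc1ccc(OC)c(OC)c1 | starting material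
7 | trimethyl({1-[3-methoxy-4,6-bis(methoxymethoxy)-2-(trimethylsilyloxy)phenyl]ethenyl}oxy)silane | C=C(O[Si](C)(C)C)c1c(OCOC)cc(OCOC)c(OC)c1O[Si](C)(C)C | intermediate
8 | enolonium species: 1-[3-methoxy-4,6-bis(methoxymethoxy)-2-(trimethylsilyloxy)phenyl]ethenyl O-bound to phenyl(tosyloxy)-λ3-iodane (BF3 coordination omitted) | C=C(OI(c1ccccc1)OS(=O)(=O)c1ccc(C)cc1)c1c(OCOC)cc(OCOC)c(OC)c1O[Si](C)(C)C | intermediate
9 | 1-[3-methoxy-4,6-bis(methoxymethoxy)-2-(trimethylsilyloxy)phenyl]-2-(2,4,5-trimethoxyphenyl)ethan-1-one | COCOc1cc(OCOC)c(C(=O)Cc2cc(OC)c(OC)cc2OC)c(O[Si](C)(C)C)c1OC | intermediate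
10 | 1-[2-hydroxy-3-methoxy-4,6-bis(methoxymethoxy)phenyl]-2-(2,4,5-trimethoxyphenyl)ethan-1-one | COCOc1cc(OCOC)c(C(=O)Cc2cc(OC)c(OC)cc2OC)c(O)c1OC | intermediate
11 | 3-(dimethylamino)-1-[2-hydroxy-3-methoxy-4,6-bis(methoxymethoxy)phenyl]-2-(2,4,5-trimethoxyphenyl)prop-2-en-1-one (alkene geometry not defined; either isomer cyclises) | COCOc1cc(OCOC)c(C(=O)C(=CN(C)C)c2cc(OC)c(OC)cc2OC)c(O)c1OC | intermediate
12 | 8-methoxy-5,7-bis(methoxymethoxy)-3-(2,4,5-trimethoxyphenyl)-4H-chromen-4-one | COCOc1cc(OCOC)c2c(=O)c(-c3cc(OC)c(OC)cc3OC)coc2c1OC | intermediate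
13 | isocaviunin (5,7-dihydroxy-8-methoxy-3-(2,4,5-trimethoxyphenyl)-4H-chromen-4-one) | COc1cc(OC)c(-c2coc3c(OC)c(O)cc(O)c3c2=O)cc1OC | intermediate
14 | 2-methylbut-3-en-2-ol | CC(C)(O)C=C | starting material
15 | 6-prenylisocaviunin | COc1cc(OC)c(-c2coc3c(OC)c(O)c(CC=C(C)C)c(O)c3c2=O)cc1OC | target

## Step count and risks

Total steps: 5. Longest linear sequence: 5 (1 → 4 → 5 → 10 → 13 → 15); 2, 6 and 14 are bought.

**Step 3 (most likely to fail).** The enolonium can be lost to 5-exo attack by an ortho ether oxygen (giving a benzofuran-3-one), to tosylate capture, or to I(III) attack on the electron-rich A ring, and the trimethoxyarene is a weaker nucleophile than the indoles used in known cases. The fallback sets out from 5 and comes back at 13. Claisen–Schmidt condensation of 5 with commercial 2,4,5-trimethoxybenzaldehyde (KOH, EtOH, rt) gives the chalcone (E)-1-[2-hydroxy-3-methoxy-4,6-bis(methoxymethoxy)phenyl]-3-(2,4,5-trimethoxyphenyl)prop-2-en-1-one F1. Oxidative 1,2-aryl shift with Tl(NO3)3·3H2O in MeOH/HC(OMe)3 gives the racemic acetal 1-[2-hydroxy-3-methoxy-4,6-bis(methoxymethoxy)phenyl]-3,3-dimethoxy-2-(2,4,5-trimethoxyphenyl)propan-1-one F2, whose stereocentre disappears in the next operation. HCl/MeOH at 60 °C then closes the ring and removes both MOM groups to give 13. The polarity reversal at the α-carbon is kept, but the bond is made intramolecularly by migration of the electron-rich aryl group.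

**Step 5.** Direct C-prenylation typically gives 25–40 % with recovered 13; side reactions are chroman formation with a neighbouring OH and attack on ring B. Basic conditions are avoided because 5,7-dihydroxy-8-methoxyisoflavones can ring-open and reclose to the 6-methoxy isomers. The fallback sets out from 13 and comes back at 15. Selective 7-O-alkylation (prenyl bromide, K2CO3, acetone, rt; the chelated 5-OH stays free) gives 5-hydroxy-8-methoxy-7-[(3-methylbut-2-en-1-yl)oxy]-3-(2,4,5-trimethoxyphenyl)-4H-chromen-4-one F3. Montmorillonite K10 in CH2Cl2 (0 °C → rt) then effects the acid-clay 1,3-shift of the prenyl group from O to the only open ortho carbon, C6, giving 15.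

**Step 2.** The regiochemistry rests on steric discrimination between the two ortho OH groups; if the C2 oxygen proves the more reactive one, the wrong bis-MOM isomer forms and the 6-methoxy series results. The fallback sets out from 4 and comes back at 5. Exhaustive protection (NaH, MOMCl, DMF, 0 °C) gives 1-[3-methoxy-2,4,6-tris(methoxymethoxy)phenyl]ethan-1-one F4. Catalytic I2 in MeOH at rt then removes one ortho acetal; this should be the doubly flanked, most twisted one at C2, by analogy with the selective AlCl3 cleavage of the corresponding ortho methyl ether. The chelated phenol that results slows loss of the second. This selects by the opposite principle (fastest-cleaving site instead of slowest-alkylating site), so whichever factor governs the C2 oxygen, one of the two ways should deliver 5.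

## Further compounds

F1 | step 3 | (E)-1-[2-hydroxy-3-methoxy-4,6-bis(methoxymethoxy)phenyl]-3-(2,4,5-trimethoxyphenyl)prop-2-en-1-one | COCOc1cc(OCOC)c(C(=O)/C=C/c2cc(OC)c(OC)cc2OC)c(O)c1OC
F2 | step 3 | 1-[2-hydroxy-3-methoxy-4,6-bis(methoxymethoxy)phenyl]-3,3-dimethoxy-2-(2,4,5-trimethoxyphenyl)propan-1-one (racemic) | COCOc1cc(OCOC)c(C(=O)C(C(OC)OC)c2cc(OC)c(OC)cc2OC)c(O)c1OC
F3 | step 5 | 5-hydroxy-8-methoxy-7-[(3-methylbut-2-en-1-yl)oxy]-3-(2,4,5-trimethoxyphenyl)-4H-chromen-4-one | COc1cc(OC)c(-c2coc3c(OC)c(OCC=C(C)C)cc(O)c3c2=O)cc1OC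
F4 | step 2 | 1-[3-methoxy-2,4,6-tris(methoxymethoxy)phenyl]ethan-1-one | CC(=O)c1c(OCOC)cc(OCOC)c(OC)c1OCOC
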